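**Retrosynthetic overview**
1. Target ⇐ hydroxy ester **28** by acid-mediated desilylation, C20–O–C7 lactonization and acetal hydrolysis; the C3 and C15 carbinols come from one late oxidation/reduction pair.
2. Rings C and D together ⇐ bridging intramolecular palladium–trimethylenemethane [3+2] cycloaddition onto an acyclic α-methylene ester (C13–C14 and C8–C15 bonds in one operation).
3. C9–C10 bond, quaternary C10 and the α-methylene ester ⇐ O-alkylation/Claisen rearrangement of a ring A hydroxymethylene enone with a Morita–Baylis–Hillman bromide.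
4. Ring A ⇐ 4,4-dimethylcyclohexa-2,5-dienone, desymmetrized by rhodium-catalysed asymmetric vinyl addition (sets C5, which controls all later centers).
5. Ring order: ring A (from the starting material) → rings C and D (step 13) → δ-lactone (step 20).

Assumption: locants C1–C20 in the explanations are those of the ent-kaurane skeleton of the target (C6 = aldehyde carbon, C7 = lactone carbonyl, C20 = lactone CH2); the route is a paper proposal and nothing in it has been run.

**Step 1**
Reactants: 1 4,4-dimethylcyclohex-2-en-1-one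
Product: 2 4,4-dimethylcyclohexa-2,5-dien-1-one
Conditions: DDQ (1.2 equiv), 1,4-dioxane, reflux
Reagents that add atoms: none
Why: DDQ dehydrogenation (oxidative α,β-desaturation) can only occur on the C5–C6 side because C4 is quaternary, so the achiral cross-conjugated dienone forms.

**Step 2**
Reactants: 2 4,4-dimethylcyclohexa-2,5-dien-1-one; 3 potassium vinyltrifluoroborate
Product: 4 (5R)-5-ethenyl-4,4-dimethylcyclohex-2-en-1-one
Conditions: [Rh(C8H12)2]PF6 (3 mol %; C8H12 = 1,5-cyclooctadiene), (R)-BINAP (3.3 mol %), PhMe/H2O 4:1, 100 °C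
Reagents that add atoms: none
Why: Rhodium-catalysed asymmetric 1,4-addition (Hayashi–Miyaura type) to one of the two homotopic enone units desymmetrizes 2 and sets the (5R) center, the (R)-BINAP choice being made by analogy with cyclohexenone additions (use (S)-BINAP if the sense proves opposite), and the more hindered remaining enone does not add a second vinyl group.

**Step 3**
Reactants: 4 (5R)-5-ethenyl-4,4-dimethylcyclohex-2-en-1-one
Product: 6 (5S)-5-(dimethoxymethyl)-4,4-dimethylcyclohex-2-en-1-one, via keto aldehyde 5 (not isolated)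
Conditions: O3, CH2Cl2/MeOH, −78 °C (Sudan red 7B end point); Me2S, −78 → 0 °C; then HC(OMe)3, TsOH·H2O (5 mol %), 0 °C
Reagents that add atoms: ozone, [O-][O+]=O (carbonyl oxygen of 5); trimethyl orthoformate, COC(OC)OC (the two methoxy groups of 6)
Why: Chemoselective ozonolysis of the isolated vinyl group (the electron-poor enone reacts far more slowly) followed by acid-catalysed acetalization in the same flask masks the future C6 aldehyde before its α-stereocenter (C5) can epimerize.

**Step 4**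
Reactants: 6 (5S)-5-(dimethoxymethyl)-4,4-dimethylcyclohex-2-en-1-one; 7 ethyl formate
Product: 8 (5R,6Z)-5-(dimethoxymethyl)-6-(hydroxymethylidene)-4,4-dimethylcyclohex-2-en-1-one
Conditions: NaH (1.2 equiv), EtOH (cat.), THF, 0 → 23 °C; AcOH quench
Reagents that add atoms: none
Why: Crossed Claisen condensation (α'-formylation); C10 is the only enolizable carbon of 6 because the γ-carbon is quaternary, so the future C20 is installed regiospecifically as the chelated enol without touching C5.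

**Step 5**
Reactants: 9 pent-4-enal; 10 methyl acrylate
Product: 11 methyl 3-hydroxy-2-methylidenehept-6-enoate (racemic)
Conditions: DABCO (0.5 equiv), MeOH, 23 °C, 3 d
Reagents that add atoms: none
Why: Morita–Baylis–Hillman reaction of an unhindered aliphatic aldehyde; the racemic carbinol center is erased in step 6.

**Step 6**
Reactants: 11 methyl 3-hydroxy-2-methylidenehept-6-enoate
Product: 12 methyl (2Z)-2-(bromomethyl)hepta-2,6-dienoate
Conditions: NBS, Me2S, CH2Cl2, 0 → 23 °C
Reagents that add atoms: N-bromosuccinimide, BrN1C(=O)CCC1=O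
Why: Corey–Kim-type activation with SN2' delivery of bromide converts the Morita–Baylis–Hillman alcohol into the thermodynamically favoured (Z)-2-(bromomethyl)enoate and leaves the terminal alkene untouched.

**Step 7**
Reactants: 8 (5R,6Z)-5-(dimethoxymethyl)-6-(hydroxymethylidene)-4,4-dimethylcyclohex-2-en-1-one; 12 methyl (2Z)-2-(bromomethyl)hepta-2,6-dienoate
Product: 14 methyl (3S)-3-[(1S,6R)-6-(dimethoxymethyl)-1-formyl-5,5-dimethyl-2-oxocyclohex-3-en-1-yl]-2-methylidenehept-6-enoate, via alkoxymethylene enone 13 (not isolated)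
Conditions: K2CO3 (1.1 equiv), 18-crown-6 (10 mol %), PhMe, 23 °C; then 110 °C
Reagents that add atoms: none
Why: O-alkylation of the acidic hydroxymethylene enone (SN2 at the primary allylic bromide) gives the (E)-enol ether 13, whose Claisen rearrangement through a chair transition state on the face anti to the C5 acetal (held pseudo-axial by allylic strain) forms C9–C10 and sets the quaternary C10 and the tertiary C9 (both S) while releasing the C20 aldehyde and the α-methylene ester.

**Step 8**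
Reactants: 14 methyl (3S)-3-[(1S,6R)-6-(dimethoxymethyl)-1-formyl-5,5-dimethyl-2-oxocyclohex-3-en-1-yl]-2-methylidenehept-6-enoate
Product: 15 methyl (3S)-3-[(1S,6R)-6-(dimethoxymethyl)-1-(hydroxymethyl)-5,5-dimethyl-2-oxocyclohex-3-en-1-yl]-2-methylidenehept-6-enoate
Conditions: NaBH4 (0.3 equiv), MeOH/CH2Cl2 1:1, −78 °C; AcOH quench
Reagents that add atoms: none
Why: Chemoselective hydride reduction: at −78 °C NaBH4 reduces the aldehyde but neither the hindered enone nor the acrylate, and no stereocenter is formed.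

**Step 9**
Reactants: 15 (primary alcohol from step 8)
Product: 16 methyl (3S)-3-[(1S,6R)-1-{[tert-butyl(dimethyl)silyl]oxymethyl}-6-(dimethoxymethyl)-5,5-dimethyl-2-oxocyclohex-3-en-1-yl]-2-methylidenehept-6-enoate
Conditions: TBSCl, imidazole, DMF, 23 °C
Reagents that add atoms: tert-butyldimethylsilyl chloride, CC(C)(C)[Si](C)(C)Cl
Why: Silylation of the neopentyl primary alcohol blocks retro-aldol loss of C20 and premature lactonization onto the acrylate ester, which must stay acyclic for step 13.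

**Step 10**
Reactants: 16 (silyl ether from step 9)
Product: 17 methyl (3S)-3-[(1S,6R)-1-{[tert-butyl(dimethyl)silyl]oxymethyl}-6-(dimethoxymethyl)-5,5-dimethyl-2-oxocyclohex-3-en-1-yl]-2-methylidene-6-oxohexanoate
Conditions: O3, CH2Cl2/MeOH 4:1, −78 °C (Sudan red 7B end point); Me2S
Reagents that add atoms: ozone, [O-][O+]=O
Why: Chemoselective ozonolysis: the monosubstituted terminal alkene is cleaved much faster than the two electron-poor alkenes, giving the C13 aldehyde.

**Step 11**
Reactants: 17 (C13 aldehyde); 18 (2-bromoprop-2-en-1-yl)trimethylsilane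
Product: 19 methyl (3S,6RS)-3-[(1S,6R)-1-{[tert-butyl(dimethyl)silyl]oxymethyl}-6-(dimethoxymethyl)-5,5-dimethyl-2-oxocyclohex-3-en-1-yl]-6-hydroxy-2-methylidene-7-[(trimethylsilyl)methyl]oct-7-enoate
Conditions: CrCl2 (4 equiv), NiCl2 (2 mol %), DMF, 23 °C
Reagents that add atoms: none
Why: Nozaki–Hiyama–Kishi coupling: the vinylchromium species adds only to the aldehyde (enone, esters and acetal tolerated), and both C13 epimers are used because this center becomes part of the allyl system in step 13.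

**Step 12**
Reactants: 19 (allylic alcohol from step 11)
Product: 20 methyl (3S,6RS)-6-acetoxy-3-[(1S,6R)-1-{[tert-butyl(dimethyl)silyl]oxymethyl}-6-(dimethoxymethyl)-5,5-dimethyl-2-oxocyclohex-3-en-1-yl]-2-methylidene-7-[(trimethylsilyl)methyl]oct-7-enoate
Conditions: Ac2O, Et3N, DMAP (10 mol %), CH2Cl2, 0 → 23 °C
Reagents that add atoms: acetic anhydride, CC(=O)OC(C)=O
Why: DMAP-catalysed acetylation gives the 2-(silylmethyl)allyl acetate needed to generate a trimethylenemethane–palladium species; no stereochemical consequence.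

**Step 13**
Reactants: 20 (silylmethyl allyl acetate)
Product: 21 methyl (1R,2S,5R)-2-[(1S,6R)-1-{[tert-butyl(dimethyl)silyl]oxymethyl}-6-(dimethoxymethyl)-5,5-dimethyl-2-oxocyclohex-3-en-1-yl]-6-methylidenebicyclo[3.2.1]octane-1-carboxylate
Conditions: Pd(OAc)2 (10 mol %), P(Oi-Pr)3 (60 mol %), PhMe (0.01 M), 100 °C
Reagents that add atoms: none
Why: Proposed new method: zerovalent palladium ionizes the allylic acetate and acetate removes the silyl group to give a trimethylenemethane–palladium zwitterion whose substituted terminus (C13) adds to the methylene carbon C14 of the acrylate through a six-membered chair in which allylic strain keeps C9–H in the acrylate plane and C10 axial, after which the ester enolate at C8 closes onto the π-allyl terminus (C15) from the face of the axial C13 substituent, so rings C and D form together with C8 and C13 bridged anti to C10 as in the target; the closest known reaction type is Trost's intramolecular palladium–trimethylenemethane [3+2] cycloaddition, which so far gives fused rather than bridged bicycles.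

**Step 14**
Reactants: 21 (bicyclic enone ester)
Product: 23 methyl (1R,2S,5R)-2-[(1S,4S,6R)-1-{[tert-butyl(dimethyl)silyl]oxymethyl}-6-(dimethoxymethyl)-4-hydroxy-5,5-dimethyl-2-oxocyclohexyl]-6-methylidenebicyclo[3.2.1]octane-1-carboxylate, via boronate 22 (not isolated)
Conditions: CuCl (10 mol %), Xantphos (10 mol %), NaOt-Bu (15 mol %), B2pin2 (1.3 equiv), MeOH (2 equiv), THF, 23 °C; then NaBO3·4H2O, THF/H2O, 23 °C
Reagents that add atoms: bis(pinacolato)diboron, CC1(C)OB(OC1(C)C)B1OC(C)(C)C(C)(C)O1 (boron of 22); sodium perborate, [Na+].[O-]OB=O (hydroxyl oxygen of 23)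
Why: Copper-catalysed conjugate borylation followed by stereoretentive perborate oxidation; the boryl group enters axially on the ring A face opposite to C20 and the axial C4 methyl, giving a provisional C3 alcohol anti to C20 that directs step 15 and is corrected in steps 18 and 19.

**Step 15**
Reactants: 23 (β-hydroxy ketone)
Product: 24 methyl (1R,2S,5R)-2-[(1S,2S,4S,6R)-1-{[tert-butyl(dimethyl)silyl]oxymethyl}-6-(dimethoxymethyl)-2,4-dihydroxy-5,5-dimethylcyclohexyl]-6-methylidenebicyclo[3.2.1]octane-1-carboxylate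
Conditions: Me4NBH(OAc)3 (5 equiv), MeCN/AcOH 1:1, −30 °C
Reagents that add atoms: none
Why: Evans–Saksena hydroxyl-directed reduction: intramolecular hydride delivery from the axial C3 alkoxyborohydride to the same face of the C1 ketone gives the 1,3-anti diol, i.e. the equatorial (1S) alcohol syn to C20 required by the target.

**Step 16**
Reactants: 24 (1,3-anti diol)
Product: 25 methyl (1R,2S,5R)-2-[(1S,2S,4S,6R)-2-acetoxy-1-{[tert-butyl(dimethyl)silyl]oxymethyl}-6-(dimethoxymethyl)-4-hydroxy-5,5-dimethylcyclohexyl]-6-methylidenebicyclo[3.2.1]octane-1-carboxylate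
Conditions: Ac2O (1.2 equiv), pyridine, DMAP (5 mol %), CH2Cl2, −20 → 0 °C
Reagents that add atoms: acetic anhydride, CC(=O)OC(C)=O
Why: Kinetic acylation: the equatorial C1 hydroxyl reacts faster than the axial C3 hydroxyl, which is flanked by the gem-dimethyl group and two syn-axial hydrogens; no stereocenter changes.

**Step 17**
Reactants: 25 (C1 monoacetate)
Product: 26 methyl (1S,2S,5R,7S)-2-[(1S,2S,4S,6R)-2-acetoxy-1-{[tert-butyl(dimethyl)silyl]oxymethyl}-6-(dimethoxymethyl)-4-hydroxy-5,5-dimethylcyclohexyl]-7-hydroxy-6-methylidenebicyclo[3.2.1]octane-1-carboxylate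
Conditions: SeO2 (0.5 equiv), t-BuOOH (3 equiv), CH2Cl2, 23 °C
Reagents that add atoms: selenium dioxide, O=[Se]=O (oxygen donor, regenerated); tert-butyl hydroperoxide, CC(C)(C)OO (terminal oxidant)
Why: Selenium dioxide allylic oxidation (ene reaction then [2,3]-sigmatropic shift) can only use the C15 hydrogens because C13 is a bridgehead, so the exocyclic alkene is kept and C15 is hydroxylated, mainly from the exo face; this configuration is erased in step 18.

**Step 18**
Reactants: 26 (3,15-diol)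
Product: 27 methyl (1S,2S,5R)-2-[(1S,2S,6S)-2-acetoxy-1-{[tert-butyl(dimethyl)silyl]oxymethyl}-6-(dimethoxymethyl)-5,5-dimethyl-4-oxocyclohexyl]-6-methylidene-7-oxobicyclo[3.2.1]octane-1-carboxylate
Conditions: Dess–Martin periodinane (3 equiv), NaHCO3, CH2Cl2, 23 °C
Reagents that add atoms: none
Why: Dess–Martin oxidation of both secondary alcohols gives the C3 ketone and the C15 enone, erasing the two provisional stereocenters without touching any epimerizable position.

**Step 19**
Reactants: 27 (3,15-diketone)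
Product: 28 methyl (1S,2S,5R,7R)-2-[(1S,2S,4R,6R)-2-acetoxy-1-{[tert-butyl(dimethyl)silyl]oxymethyl}-6-(dimethoxymethyl)-4-hydroxy-5,5-dimethylcyclohexyl]-7-hydroxy-6-methylidenebicyclo[3.2.1]octane-1-carboxylate
Conditions: NaBH4 (2 equiv), CeCl3·7H2O (2 equiv), MeOH, −78 → −20 °C
Reagents that add atoms: none
Why: Luche reduction: 1,2-hydride addition to the C15 enone from the exo face (away from the three-carbon bridge) gives the endo (15R) alcohol, and axial hydride attack on the C3 ketone from the face opposite to C20 and the axial C4 methyl gives the equatorial (3R) alcohol, while acetate and ester survive.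

**Step 20**
Reactants: 28 (silyl ether, methyl ester, dimethyl acetal)
Product: 31 target CNP0536233.1, via primary alcohol 29 (not isolated), via lactone acetal 30 (not isolated)
Conditions: 2 M aq. HCl/THF 1:4, 23 → 45 °C
Reagents that add atoms: water, O (aldehyde oxygen)
Why: Acid-mediated global unmasking: silyl ether cleavage, lactonization of the C20 alcohol onto the C7 methyl ester (six-membered transesterification) and acetal hydrolysis give the target without touching a stereocenter, the equatorial C5 aldehyde being the stable epimer.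

**Compound list**
1 | 4,4-dimethylcyclohex-2-en-1-one | CC1(C)CCC(=O)C=C1 | starting material
2 | 4,4-dimethylcyclohexa-2,5-dien-1-one | CC1(C)C=CC(=O)C=C1 | intermediate
3 | potassium vinyltrifluoroborate | [K+].F[B-](F)(F)C=C | starting material
4 | (5R)-5-ethenyl-4,4-dimethylcyclohex-2-en-1-one | O=C1C=CC(C)(C)[C@@H](C=C)C1 | intermediate
5 | (1S)-2,2-dimethyl-5-oxocyclohex-3-ene-1-carbaldehyde (not isolated) | O=C1C=CC(C)(C)[C@@H](C=O)C1 | intermediate
6 | (5S)-5-(dimethoxymethyl)-4,4-dimethylcyclohex-2-en-1-one | O=C1C=CC(C)(C)[C@@H](C(OC)OC)C1 | intermediate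
7 | ethyl formate | CCOC=O | starting material
8 | (5R,6Z)-5-(dimethoxymethyl)-6-(hydroxymethylidene)-4,4-dimethylcyclohex-2-en-1-one | O=C1C=CC(C)(C)[C@@H](C(OC)OC)/C1=C/O | intermediate
9 | pent-4-enal | C=CCCC=O | starting material
10 | methyl acrylate | C=CC(=O)OC | starting material
11 | methyl 3-hydroxy-2-methylidenehept-6-enoate (racemic) | C=CCCC(O)C(=C)C(=O)OC | intermediate
12 | methyl (2Z)-2-(bromomethyl)hepta-2,6-dienoate | C=CCC/C=C(\CBr)C(=O)OC | intermediate
13 | methyl (2E)-2-({(E)-[(6R)-6-(dimethoxymethyl)-5,5-dimethyl-2-oxocyclohex-3-en-1-ylidene]methoxy}methyl)hepta-2,6-dienoate (not isolated) | O=C1C=CC(C)(C)[C@@H](C(OC)OC)/C1=C\OC/C(C(=O)OC)=C\CCC=C | intermediate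
14 | methyl (3S)-3-[(1S,6R)-6-(dimethoxymethyl)-1-formyl-5,5-dimethyl-2-oxocyclohex-3-en-1-yl]-2-methylidenehept-6-enoate | C=C(C(=O)OC)[C@@H](CCC=C)[C@]1(C=O)C(=O)C=CC(C)(C)[C@H]1C(OC)OC | intermediate
15 | methyl (3S)-3-[(1S,6R)-6-(dimethoxymethyl)-1-(hydroxymethyl)-5,5-dimethyl-2-oxocyclohex-3-en-1-yl]-2-methylidenehept-6-enoate | C=C(C(=O)OC)[C@@H](CCC=C)[C@]1(CO)C(=O)C=CC(C)(C)[C@H]1C(OC)OC | intermediate
16 | methyl (3S)-3-[(1S,6R)-1-{[tert-butyl(dimethyl)silyl]oxymethyl}-6-(dimethoxymethyl)-5,5-dimethyl-2-oxocyclohex-3-en-1-yl]-2-methylidenehept-6-enoate | C=C(C(=O)OC)[C@@H](CCC=C)[C@]1(CO[Si](C)(C)C(C)(C)C)C(=O)C=CC(C)(C)[C@H]1C(OC)OC | intermediate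
17 | methyl (3S)-3-[(1S,6R)-1-{[tert-butyl(dimethyl)silyl]oxymethyl}-6-(dimethoxymethyl)-5,5-dimethyl-2-oxocyclohex-3-en-1-yl]-2-methylidene-6-oxohexanoate | C=C(C(=O)OC)[C@@H](CCC=O)[C@]1(CO[Si](C)(C)C(C)(C)C)C(=O)C=CC(C)(C)[C@H]1C(OC)OC | intermediate
18 | (2-bromoprop-2-en-1-yl)trimethylsilane | C=C(Br)C[Si](C)(C)C | starting material
19 | methyl (3S,6RS)-3-[(1S,6R)-1-{[tert-butyl(dimethyl)silyl]oxymethyl}-6-(dimethoxymethyl)-5,5-dimethyl-2-oxocyclohex-3-en-1-yl]-6-hydroxy-2-methylidene-7-[(trimethylsilyl)methyl]oct-7-enoate | C=C(C(=O)OC)[C@@H](CCC(O)C(=C)C[Si](C)(C)C)[C@]1(CO[Si](C)(C)C(C)(C)C)C(=O)C=CC(C)(C)[C@H]1C(OC)OC | intermediate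
20 | methyl (3S,6RS)-6-acetoxy-3-[(1S,6R)-1-{[tert-butyl(dimethyl)silyl]oxymethyl}-6-(dimethoxymethyl)-5,5-dimethyl-2-oxocyclohex-3-en-1-yl]-2-methylidene-7-[(trimethylsilyl)methyl]oct-7-enoate | C=C(C(=O)OC)[C@@H](CCC(OC(C)=O)C(=C)C[Si](C)(C)C)[C@]1(CO[Si](C)(C)C(C)(C)C)C(=O)C=CC(C)(C)[C@H]1C(OC)OC | intermediate
21 | methyl (1R,2S,5R)-2-[(1S,6R)-1-{[tert-butyl(dimethyl)silyl]oxymethyl}-6-(dimethoxymethyl)-5,5-dimethyl-2-oxocyclohex-3-en-1-yl]-6-methylidenebicyclo[3.2.1]octane-1-carboxylate | C=C1C[C@]2(C(=O)OC)C[C@H]1CC[C@H]2[C@]1(CO[Si](C)(C)C(C)(C)C)C(=O)C=CC(C)(C)[C@H]1C(OC)OC | intermediate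
22 | methyl (1R,2S,5R)-2-[(1S,4S,6R)-1-{[tert-butyl(dimethyl)silyl]oxymethyl}-6-(dimethoxymethyl)-5,5-dimethyl-2-oxo-4-(4,4,5,5-tetramethyl-1,3,2-dioxaborolan-2-yl)cyclohexyl]-6-methylidenebicyclo[3.2.1]octane-1-carboxylate (not isolated) | C=C1C[C@]2(C(=O)OC)C[C@H]1CC[C@H]2[C@]1(CO[Si](C)(C)C(C)(C)C)C(=O)C[C@H](B3OC(C)(C)C(C)(C)O3)C(C)(C)[C@H]1C(OC)OC | intermediate
23 | methyl (1R,2S,5R)-2-[(1S,4S,6R)-1-{[tert-butyl(dimethyl)silyl]oxymethyl}-6-(dimethoxymethyl)-4-hydroxy-5,5-dimethyl-2-oxocyclohexyl]-6-methylidenebicyclo[3.2.1]octane-1-carboxylate | C=C1C[C@]2(C(=O)OC)C[C@H]1CC[C@H]2[C@]1(CO[Si](C)(C)C(C)(C)C)C(=O)C[C@H](O)C(C)(C)[C@H]1C(OC)OC | intermediate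
24 | methyl (1R,2S,5R)-2-[(1S,2S,4S,6R)-1-{[tert-butyl(dimethyl)silyl]oxymethyl}-6-(dimethoxymethyl)-2,4-dihydroxy-5,5-dimethylcyclohexyl]-6-methylidenebicyclo[3.2.1]octane-1-carboxylate | C=C1C[C@]2(C(=O)OC)C[C@H]1CC[C@H]2[C@]1(CO[Si](C)(C)C(C)(C)C)[C@@H](O)C[C@H](O)C(C)(C)[C@H]1C(OC)OC | intermediate
25 | methyl (1R,2S,5R)-2-[(1S,2S,4S,6R)-2-acetoxy-1-{[tert-butyl(dimethyl)silyl]oxymethyl}-6-(dimethoxymethyl)-4-hydroxy-5,5-dimethylcyclohexyl]-6-methylidenebicyclo[3.2.1]octane-1-carboxylate | C=C1C[C@]2(C(=O)OC)C[C@H]1CC[C@H]2[C@]1(CO[Si](C)(C)C(C)(C)C)[C@@H](OC(C)=O)C[C@H](O)C(C)(C)[C@H]1C(OC)OC | intermediate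
26 | methyl (1S,2S,5R,7S)-2-[(1S,2S,4S,6R)-2-acetoxy-1-{[tert-butyl(dimethyl)silyl]oxymethyl}-6-(dimethoxymethyl)-4-hydroxy-5,5-dimethylcyclohexyl]-7-hydroxy-6-methylidenebicyclo[3.2.1]octane-1-carboxylate (major C15 epimer) | C=C1[C@H](O)[C@]2(C(=O)OC)C[C@H]1CC[C@H]2[C@]1(CO[Si](C)(C)C(C)(C)C)[C@@H](OC(C)=O)C[C@H](O)C(C)(C)[C@H]1C(OC)OC | intermediate
27 | methyl (1S,2S,5R)-2-[(1S,2S,6S)-2-acetoxy-1-{[tert-butyl(dimethyl)silyl]oxymethyl}-6-(dimethoxymethyl)-5,5-dimethyl-4-oxocyclohexyl]-6-methylidene-7-oxobicyclo[3.2.1]octane-1-carboxylate | C=C1C(=O)[C@]2(C(=O)OC)C[C@H]1CC[C@H]2[C@]1(CO[Si](C)(C)C(C)(C)C)[C@@H](OC(C)=O)CC(=O)C(C)(C)[C@H]1C(OC)OC | intermediate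
28 | methyl (1S,2S,5R,7R)-2-[(1S,2S,4R,6R)-2-acetoxy-1-{[tert-butyl(dimethyl)silyl]oxymethyl}-6-(dimethoxymethyl)-4-hydroxy-5,5-dimethylcyclohexyl]-7-hydroxy-6-methylidenebicyclo[3.2.1]octane-1-carboxylate | C=C1[C@@H](O)[C@]2(C(=O)OC)C[C@H]1CC[C@H]2[C@]1(CO[Si](C)(C)C(C)(C)C)[C@@H](OC(C)=O)C[C@@H](O)C(C)(C)[C@H]1C(OC)OC | intermediate
29 | methyl (1S,2S,5R,7R)-2-[(1S,2S,4R,6R)-2-acetoxy-6-(dimethoxymethyl)-4-hydroxy-1-(hydroxymethyl)-5,5-dimethylcyclohexyl]-7-hydroxy-6-methylidenebicyclo[3.2.1]octane-1-carboxylate (not isolated) | C=C1[C@@H](O)[C@]2(C(=O)OC)C[C@H]1CC[C@H]2[C@]1(CO)[C@@H](OC(C)=O)C[C@@H](O)C(C)(C)[C@H]1C(OC)OC | intermediate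
30 | dimethyl acetal of the target at C6, i.e. the 7,20-lactone with C5 bearing CH(OMe)2 (not isolated) | C=C1[C@@H](O)[C@]23C[C@H]1CC[C@H]2[C@]1(COC3=O)[C@@H](OC(C)=O)C[C@@H](O)C(C)(C)[C@H]1C(OC)OC | intermediate
31 | CNP0536233.1: (1S,3R,5R,8S,9S,10S,13R,15R)-1-acetoxy-3,15-dihydroxy-6-oxo-6,7-secokaur-16-en-7,20-olide (ent-kaurane locants) | C=C1[C@@H]2CC[C@@H]3[C@](C2)(C(=O)OC[C@]32[C@@H](OC(C)=O)C[C@@H](O)C(C)(C)[C@H]2C=O)[C@@H]1O | target

**Step count:** 20 steps in total. The longest linear sequence is 18 steps (steps 1–4 and 7–20); steps 5 and 6 make the second fragment.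

**Steps most likely to fail, with fallbacks**

Step 13 (bridging cycloaddition). The risks are simple protonation of the Michael adduct, formation of the C13 epimer that cannot bridge, and competing reaction at the ring A enone. The fallback sets out from aldehyde 17, builds rings C and D one after the other, and returns at 21. Nozaki–Hiyama–Kishi addition of 2-bromopropene (CrCl2, NiCl2 cat.) gives the isopropenyl carbinol F2. CBr4/PPh3 converts it into the allylic bromide F3 (either allylic isomer gives the same radical). Slow addition of Bu3SnH/AIBN in benzene at 80 °C closes ring C by 6-endo cyclization of the allylic radical onto the acrylate, giving the isopropenylcyclohexane ester F4; its 1,4-trans isomer is the one that can bridge. LiN(i-Pr)2/TBSCl gives the ketene silyl acetal F5 (ring A has no enolizable hydrogen). Stoichiometric Pd(OAc)2 in DMSO at 45 °C (oxidative cycloalkenylation mediated by divalent palladium) then forms the C8–C15 bond with the exocyclic alkene and delivers 21.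

Step 7 (O-alkylation/Claisen). The risks are competing C-alkylation at the bromomethyl carbon and loss of C9/C10 diastereocontrol if the (Z)-enol ether or a boat transition state takes part. The fallback sets out from alcohol 11 and enone 8 and returns at 14. Boc2O/DMAP converts 11 into the tert-butyl carbonate F1. A chiral Lewis base (β-isocupreidine, 10 mol %, PhMe, 23 °C) then adds to F1 in SN2' fashion, and the enolate of 8 attacks the resulting allylammonium salt at the substituted carbon (second SN2'). This ionic allylic alkylation gives 14 directly, with the catalyst rather than a sigmatropic transition state controlling C9.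

Step 16 (selective acetylation of the C1 hydroxyl). The risk is competing acetylation of the C3 hydroxyl. The fallback sets out from enone 21, avoids any diol, and returns at 25. Nucleophilic epoxidation (t-BuOOH, DBU) on the face opposite to C20 gives the epoxy ketone F6. NaBH4/CeCl3 delivers hydride to C1 from the same less hindered face and gives the epoxy alcohol F7 with the C1 hydroxyl syn to C20. Ac2O/pyridine gives the epoxy acetate F8, which has no second hydroxyl. MgI2 opens the oxirane trans-diaxially at the unhindered C2 to give the iodohydrin F9, which is reduced in the same flask with Bu3SnH/AIBN to 25.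

**Further compounds**
F1 | step 7 | methyl 3-[(tert-butoxycarbonyl)oxy]-2-methylidenehept-6-enoate (racemic) | C=CCCC(OC(=O)OC(C)(C)C)C(=C)C(=O)OC
F2 | step 13 | methyl (3S,6RS)-3-[(1S,6R)-1-{[tert-butyl(dimethyl)silyl]oxymethyl}-6-(dimethoxymethyl)-5,5-dimethyl-2-oxocyclohex-3-en-1-yl]-6-hydroxy-7-methyl-2-methylideneoct-7-enoate | C=C(C(=O)OC)[C@@H](CCC(O)C(C)=C)[C@]1(CO[Si](C)(C)C(C)(C)C)C(=O)C=CC(C)(C)[C@H]1C(OC)OC
F3 | step 13 | methyl (3S,6RS)-6-bromo-3-[(1S,6R)-1-{[tert-butyl(dimethyl)silyl]oxymethyl}-6-(dimethoxymethyl)-5,5-dimethyl-2-oxocyclohex-3-en-1-yl]-7-methyl-2-methylideneoct-7-enoate | C=C(C(=O)OC)[C@@H](CCC(Br)C(C)=C)[C@]1(CO[Si](C)(C)C(C)(C)C)C(=O)C=CC(C)(C)[C@H]1C(OC)OC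
F4 | step 13 | methyl (1RS,2R,5R)-2-[(1S,6R)-1-{[tert-butyl(dimethyl)silyl]oxymethyl}-6-(dimethoxymethyl)-5,5-dimethyl-2-oxocyclohex-3-en-1-yl]-5-(prop-1-en-2-yl)cyclohexane-1-carboxylate | COC(=O)C1C[C@H](C(C)=C)CC[C@H]1[C@]1(CO[Si](C)(C)C(C)(C)C)C(=O)C=CC(C)(C)[C@H]1C(OC)OC
F5 | step 13 | tert-butyldimethylsilyl methyl ketene acetal of F4 | COC(O[Si](C)(C)C(C)(C)C)=C1C[C@H](C(C)=C)CC[C@H]1[C@]1(CO[Si](C)(C)C(C)(C)C)C(=O)C=CC(C)(C)[C@H]1C(OC)OC
F6 | step 16 | 2,3-epoxy ketone of 21 (ring A oxirane anti to C20) | C=C1C[C@]2(C(=O)OC)C[C@H]1CC[C@H]2[C@]1(CO[Si](C)(C)C(C)(C)C)C(=O)[C@@H]3O[C@@H]3C(C)(C)[C@H]1C(OC)OC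
F7 | step 16 | 2,3-epoxy-1-ol from F6 (C1 hydroxyl syn to C20) | C=C1C[C@]2(C(=O)OC)C[C@H]1CC[C@H]2[C@]1(CO[Si](C)(C)C(C)(C)C)[C@@H](O)[C@@H]3O[C@@H]3C(C)(C)[C@H]1C(OC)OC
F8 | step 16 | C1 acetate of F7 | C=C1C[C@]2(C(=O)OC)C[C@H]1CC[C@H]2[C@]1(CO[Si](C)(C)C(C)(C)C)[C@@H](OC(C)=O)[C@@H]3O[C@@H]3C(C)(C)[C@H]1C(OC)OC
F9 | step 16 | trans-diaxial 2-iodo-3-hydroxy compound from F8 (iodine syn to C20, hydroxyl anti to C20) | C=C1C[C@]2(C(=O)OC)C[C@H]1CC[C@H]2[C@]1(CO[Si](C)(C)C(C)(C)C)[C@@H](OC(C)=O)[C@@H](I)[C@H](O)C(C)(C)[C@H]1C(OC)OC
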